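## Structural features

Locants used throughout: the bicyclo[2.2.2]oct-5-ene has bridgeheads C1 and C4, C2 (lactone carbonyl carbon attached), C3 (oxolane attached), C5 (methyl-bearing alkene carbon, next to C4), C6 (alkene CH), C7 (isopropyl, next to C1) and C8 (CH2). The oxolane is O1', C2' (on C3), C3' (lactone oxygen), C4' (free hydroxyl) and C5' (phenyl).

The target (C23H28O4) is this bicyclooctene with a δ-lactone cis-fused across C2–C3 and the oxolane cis-fused to the lactone across C2'–C3'. It has nine stereocentres: C1, C2, C3, C4 and C7 on the bicycle, and the contiguous row C2'–C3'–C4'–C5' on the oxolane. Both lactone attachments on the bicycle are endo (syn to C5=C6), and the isopropyl group leans toward the same alkene from the other bridge, so the ring alkene is screened on both faces. On the oxolane, the bicyclic substituent at C2', the lactone oxygen at C3' and the phenyl at C5' share one face; only the C4' hydroxyl is on the other, so the two oxygens are trans and the lactone oxygen sits on the crowded face. Fragile points are the lactone (base), the benzylic C5'–O1' ether (strong acid, hydrogenolysis), and the trisubstituted ring alkene (electrophilic oxidants; acid in the presence of an endo carboxyl). In addition, any intermediate with a free C2' hydroxyl cis to a C2 ester can close a γ-lactone. The real difficulty is placing the C3' oxygen on the hindered face while a second, more electron-rich alkene is present. The key step exploits two facts: the C2 carboxyl is tethered so that its oxygen reaches C3' through a six-membered ring (O–C(=O)–C2–C3–C2'–C3'), and a 2,5-cis dihydrofuran can only be dihydroxylated on its open face, which puts the C3'–O bond of the derived cyclic sulfate anti to that carboxylate.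

## Logic of the disconnections

20 to 19: the S–O bond of the sulfate monoester on O4' is cut. The sulfate is what remains of the leaving group of the key step, so this places that step last. The forward hydrolysis must spare the lactone, the benzylic ether and the ring alkene, which calls for catalytic acid and little water.

19 to 18 (key disconnection): the lactone C3'–O bond is cut. It can be formed with inversion from a cis-diol derivative, which turns the hindered-face oxygen problem into an open-face dihydroxylation and removes one ring. The forward step needs attack at C3' and not at C4', and a clean SN2 course. Compounds 18 and 19 differ from 20 only in the configuration at C3' and in the sulfate on O4'; no structural correction is needed.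

18 to 17: the ester O–CH2 bond of a 2-(trimethylsilyl)ethyl ester is cut. The carboxylate must not exist before the cyclic sulfate is in place, and it must be released without hydroxide or strong acid. The ester has to survive steps 6 to 10, and fluoride must trigger the release faster than it attacks the sulfate.

17 to 16 to 15: the two S–O bonds and then the two C–O bonds at C3' and C4' are cut, which returns the oxolane to an alkene. The forward demands are osmylation of the dihydrofuran alkene in preference to the ring alkene, on the face anti to both substituents, and formation of the sulfate without a ruthenium oxidant that could cleave the ring alkene.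

15 to 14: the C3'=C4' bond is cut (ring-closing metathesis), which opens the oxolane to a bis-allylic ether. The 2,5-cis relationship then depends only on the configurations at C2' and C5'.

14 to 13 to 12 to 9: the terminal C=C is cut (methylenation of an aldehyde), and then the ester carbon and the aldehyde carbon are reconnected into a cyclopentanone. The cis-1,2 relationship of the carboxyl and the side chain on the bicycle thus becomes a ring fusion. Forward, this needs oxygenation at the CH2 side of the ketone without β-elimination of the C2' ether, and a cleavage that delivers the ester directly.

9 to 8 to 5 plus 7: the C5'–O1' ether bond is cut. A branched-selective allylic substitution sets C5' under catalyst control. The ether is made before the ring is cleaved: once C2 carries an ester, a free C2' hydroxyl cis to it would close a γ-lactone under the alkoxide conditions of the etherification. The ketone is masked as a ketal in 5 and 8 so that no β-hydroxy ketone is exposed to base. Compound 7 comes from 6 in one step.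

5 to 4 to 3: the ketal C–O bonds and the O–Si bond are cut; this is protecting-group bookkeeping with no change in skeleton.

3 to 1 plus 2: the C1–C2 and C3–C4 bonds are cut (Diels–Alder). This is the largest simplification: two commercial compounds deliver the bicycle with C1, C2, C3 and C4, while C7 and C2' come from the chiral pool. The forward step must combine para regiochemistry, endo orientation, and attack anti to isopropyl on the diene and anti to the silyloxy group on the enone.

## Other disconnections considered

Alternative 1: The cut removes the C7–C8 bridge (bonds C1–C7 and C4–C8), so the carbocycle would come from an aromatic ring instead of a terpene. Forward, the enantiopure spiro-ketal cyclohexa-2,4-dienone A2, a masked o-benzoquinone, would add the unsubstituted vinyl group of isoprene A3 across its diene termini to give the endo-isopropenyl bicyclooctenone A1.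
- In its favour: the partners are cheap, dienones of this kind should cycloadd without a Lewis acid, and A1 already has the C5 methyl group, the C5=C6 alkene and the C7 substituent in the right relative orientation.
- Against it here: A1 has a ketone at C2 and a ketal carbon at C3, that is, oxygen where the target needs the carboxyl carbon and C2'. Two C–C bonds would still have to be made at neighbouring hindered carbonyl carbons with both new centres endo. The isopropenyl group must later be hydrogenated beside the ring alkene, A3 can also react through its other double bond or as a diene, and the absolute configuration hangs on the spiro centre of A2, which needs its own asymmetric synthesis.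
- Comparison: structurally, the chosen plan reaches a far more advanced bicycle in its first step (3 has all five ring stereocentres, C2' and both side-chain carbons). Mechanistically both open with a [4+2] reaction. In step count the alternative would be clearly longer, because its key step does not address the oxolane or the lactone. It is the better plan on one point: its cycloaddition does not need Lewis-acid activation of a poor cyclopentenone dienophile beside an acid-sensitive diene, which is the weakest step of the chosen route. It is the equal of the chosen plan in letting one stereocentre steer the facial sense of the cycloaddition.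

Alternative 2: The cut is the C3–C2' bond, with the lactone C3'–O bond already present as an ester tether. Forward, the selenide ester A5 would be reduced to the C2' radical, which adds to the β-carbon C3 of the unsaturated ester in a 6-endo cyclisation; hydrogen transfer to C2 then gives A4, the silyl ether of the target.
- In its favour: it is highly convergent (two halves joined by acylation), the lactone oxygen on the crowded face is introduced by esterification with retention, the cis fusion at C2'/C3' is enforced by the tether, and no dihydroxylation beside the ring alkene is needed.
- Against it here: ester-tethered radicals cyclise slowly because the ester prefers its extended rotamer, so simple reduction is likely to compete. The radical must choose the face of C3 syn to the C5=C6 bridge, and only the shape of the diene directs it. The acyl half of A5 is a bicyclo[2.2.2]octadiene, a ring system prone to cycloreversion to an arene. The alkoxy half of A5 needs the full phenyl/oxygen/oxygen stereotriad plus the selenide, so the trans-diol problem is moved into a fragment synthesis, not solved.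
- Comparison: on convergence and on the number of stereocentres set in the key step (three against one) the alternative is the better plan. On mechanism, the chosen SN2 closure is stereospecific whereas the radical closure is only stereoselective. On step count the two are probably comparable once the oxolane fragment is included, and the chosen route leaves fewer open selectivity questions at the decisive bond.

Alternative 3: The cut is the C1–C2 bond. Forward, the cis-fused tertiary allylic δ-lactone A7 would be converted into its silyl ketene acetal, which rearranges through a boat-like [3,3] transition state: C2 bonds to C1, the C5=C6 alkene with its methyl group appears, and the lactone contracts to the bicyclooctene acid A6, the bis-silylated seco acid of the target.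
- In its favour: chirality is transferred suprafacially from the carbinol carbon to C1, and C2 is fixed by the ring-constrained ketene acetal, so the endo acid and the ring alkene arise together without any facial choice by an external reagent. No Lewis acid or oxidant touches the bicycle, and the final lactonisation is an ordinary acylation with retention.
- Against it here: A7 is itself demanding. It has four stereocentres on the carbocyclic side, including the C3–C4 bond, which must be made with control, and it needs the complete oxolane with its trans-diol already in place. Enolisation of a hindered lactone can expel the allylic carboxylate, and the boat transition state must accommodate the large oxolane.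
- Comparison: structurally the alternative postpones the bicycle and front-loads the oxolane, the reverse of the chosen plan. Mechanistically its key step is the more reliable in stereochemical terms (a concerted rearrangement against an intermolecular cycloaddition plus an SN2 closure), and on that point it is the better plan. In step count it would be longer, since the chosen route obtains the whole bicycle in one step from two commercial compounds, and the alternative offers no answer of its own to placing the C3' oxygen on the hindered face.

Key step: step 11

Assumption: the (Sa,Sc,Sc) phosphoramidite is taken to be the enantiomer that gives the (S)-1-phenylallyl ether, by analogy with the usual sense of induction of this catalyst family; the mirror-image ligand is used if a model etherification shows the opposite sense.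
Assumption: the configuration of the carbinol carbon created in step 5 (compounds 11 and 12) is left undefined, because this carbon becomes the aldehyde carbon in step 6.

Step 1
Reactants: 1 (R)-α-phellandrene; 2 (R)-4-(tert-butyldimethylsilyloxy)cyclopent-2-en-1-one
Product: 3 tricyclic silyloxy ketone (cyclopentanone cis-fused across C2–C3 on the endo side; C=O on C2; silyloxy carbon, the future C2', on C3 with the silyloxy group trans to the C3–C4 bond; 5-methyl; 7-isopropyl syn to C5=C6)
Conditions: EtAlCl2 (0.4 equiv), 1 (3 equiv), PhMe, −40 → 0 °C
Reagents that add atoms: none
Why: Lewis-acid-promoted Diels–Alder reaction in which the enone β-carbon bonds to the diene terminus next to the methyl-bearing carbon (para orientation), the carbonyl lies endo, the diene reacts anti to isopropyl and the enone anti to the silyloxy group; for this pair of enantiomers all four preferences converge on 3, which sets C1, C2, C3 and C4 while C7 and C2' come from the chiral pool. Any antipode present in 1 would have to react in a mismatched sense, so the step should also upgrade stereochemical purity.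

Step 2
Reactants: 3 tricyclic silyloxy ketone
Product: 5 hydroxy dimethyl ketal, via silyl dimethyl ketal 4 (not isolated)
Conditions: HC(OMe)3, CSA (0.2 equiv), MeOH, 0 °C → rt; Et3N quench
Reagents that add atoms: methanol CO; trimethyl orthoformate COC(OC)OC
Why: Acid-catalysed ketalisation with orthoformate as water scavenger, followed in the same pot by methanolysis of the secondary silyl ether. The ketal removes the β-hydroxy ketone relationship (elimination, retro-aldol) before any alkoxide chemistry, and no stereocentre is touched.

Step 3
Reactants: 6 (E)-cinnamyl alcohol
Product: 7 tert-butyl (E)-cinnamyl carbonate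
Conditions: Boc2O, Bu4NHSO4 (cat.), 30% aq. NaOH, CH2Cl2, 0 °C → rt
Reagents that add atoms: di-tert-butyl dicarbonate CC(C)(C)OC(=O)OC(=O)OC(C)(C)C
Why: Phase-transfer acylation of a primary allylic alcohol. The tert-butyl carbonate is chosen because its leaving group gives only tert-butoxide, a poor competitor for the allyl-iridium intermediate of step 4.

Step 4
Reactants: 5 hydroxy dimethyl ketal; 7 tert-butyl (E)-cinnamyl carbonate
Product: 9 alkoxy ketone carrying the (S)-1-phenylprop-2-en-1-yl ether on the future C2', via ketal ether 8 (not isolated)
Conditions: n-BuLi, THF, 0 °C; CuI; then 7, [Ir(cod)Cl]2 (2 mol %), (Sa,Sc,Sc)-O,O'-(1,1'-binaphthalene-2,2'-diyl) N,N-bis(1-phenylethyl)phosphoramidite (4 mol %, pre-activated with n-PrNH2), THF, rt; then 5% aq. oxalic acid, THF, rt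
Reagents that add atoms: water O
Why: Iridium-catalysed allylic etherification of a copper alkoxide through a cyclometallated phosphoramidite allyl complex, which is attacked at the substituted terminus and sets C5' as (S) under catalyst control; mild aqueous acid then unmasks the ketone. Because the ether is made while the future carboxyl carbon is still a ketal carbon, no hydroxy ester able to close a γ-lactone ever appears.

Step 5
Reactants: 9 alkoxy ketone
Product: 12 α-hydroxy ketone (hydroxyl on the former CH2 carbon), via silyl enol ether 10 (not isolated), via silyloxy ketone 11 (not isolated)
Conditions: LiN(SiMe3)2, Me3SiCl, THF, −78 °C; pentane, filter, evaporate; mCPBA, CH2Cl2, −20 °C; 1 M HCl, THF, 0 °C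
Reagents that add atoms: 3-chloroperoxybenzoic acid OOC(=O)c1cccc(Cl)c1; chlorotrimethylsilane C[Si](C)(C)Cl (silicon only in 10 and 11)
Why: Rubottom oxidation: kinetic deprotonation at the unhindered CH2 with in situ silylation keeps the enolate short-lived so that the β-alkoxy group is not expelled, and the peracid should attack the electron-rich silyl enol ether much faster than the doubly screened ring alkene or the terminal vinyl group. The configuration of the new carbinol carbon is irrelevant.

Step 6
Reactants: 12 α-hydroxy ketone
Product: 13 ester aldehyde (2-(trimethylsilyl)ethyl ester on C2; side chain CH(CHO)–O–CH(Ph)CH=CH2 on C3)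
Conditions: Pb(OAc)4, Me3SiCH2CH2OH (10 equiv), PhMe, 0 °C → rt
Reagents that add atoms: 2-(trimethylsilyl)ethanol C[Si](C)(C)CCO
Why: Criegee-type cleavage of an α-hydroxy ketone by Pb(OAc)4 through the hemiketal formed with the added alcohol; the carbonyl carbon leaves as the ester on C2 and the carbinol carbon as the aldehyde on C2', still cis on the bicycle. No stereocentre is formed.

Step 7
Reactants: 13 ester aldehyde
Product: 14 diene ester (side chain CH(CH=CH2)–O–CH(Ph)CH=CH2 on C3)
Conditions: Ph3PCH3Br, KN(SiMe3)2, THF, 0 °C; then 13, −78 → 0 °C
Reagents that add atoms: methylenetriphenylphosphorane C=P(c1ccccc1)(c1ccccc1)c1ccccc1 (from methyltriphenylphosphonium bromide C[P+](c1ccccc1)(c1ccccc1)c1ccccc1.[Br-])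
Why: Wittig methylenation; a slight excess of phosphonium salt over base and low temperature should keep the α-alkoxy stereocentre C2' from epimerising, and the ester is inert to the ylide.

Step 8
Reactants: 14 diene ester
Product: 15 2,5-cis-2,5-dihydrofuran ester
Conditions: second-generation Grubbs catalyst (3 mol %), CH2Cl2 (0.005 M), 40 °C
Reagents that add atoms: none
Why: Ring-closing metathesis of two monosubstituted alkenes to a five-membered ring with loss of ethene; the hindered trisubstituted ring alkene should not take part, and the cis relationship of the C2' and C5' substituents follows from the two existing stereocentres.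

Step 9
Reactants: 15 2,5-cis-2,5-dihydrofuran ester
Product: 16 diol ester (both hydroxyls anti to the C2' and C5' substituents)
Conditions: OsO4 (2 mol %), NMO (1.3 equiv), acetone/H2O (9:1), 0 °C
Reagents that add atoms: osmium tetroxide O=[Os](=O)(=O)=O; N-methylmorpholine N-oxide C[N+]1([O-])CCOCC1
Why: Catalytic cis-dihydroxylation by [3+2] addition of OsO4 on the only open face of the dihydrofuran, anti to both the bicyclic and the phenyl substituent, which sets C3' and C4' by substrate control. Selectivity over the more electron-rich ring alkene rests on the steric screening of both of its faces (isopropyl on one, the endo substituents on the other), and the reaction is stopped as soon as 15 is consumed.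

Step 10
Reactants: 16 diol ester
Product: 17 cyclic sulfate ester
Conditions: NaH, 1,1'-sulfonyldiimidazole, DMF, −40 → −20 °C
Reagents that add atoms: 1,1'-sulfonyldiimidazole O=S(=O)(n1ccnc1)n1ccnc1
Why: Attack of the bis-alkoxide on sulfuryl diimidazole closes the five-membered cyclic sulfate on the cis-diol directly at the sulfate oxidation level, so no ruthenium oxidant that could cleave the ring alkene is needed; C3' and C4' keep their configuration.

Step 11
Reactants: 17 cyclic sulfate ester
Product: 19 hydrogen sulfate ester of the target at O4' (as its tetrabutylammonium salt), via cyclic sulfate carboxylic acid 18 (not isolated)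
Conditions: Bu4NF (1.3 equiv), THF, 0 °C → rt
Reagents that add atoms: none
Why: Fluoride attacks silicon of the 2-(trimethylsilyl)ethyl ester, which fragments to ethene and the tetrabutylammonium carboxylate of 18; this carboxylate then opens the cyclic sulfate by intramolecular SN2 attack at C3'. The closest known reaction type is the opening of 1,2-cyclic sulfates, used as epoxide surrogates, by carboxylate nucleophiles. The δ-lactone closes in a 6-exo-tet mode (O–C(=O)–C2–C3–C2'–C3'), with the breaking C3'–O bond outside the new ring. The one new stereocentre, C3', is set by stereospecific backside attack: the sulfate oxygens lie on the face anti to the C2' substituent, so the carboxylate arrives on the face of its own tether, the lactone becomes cis-fused and its oxygen ends trans to O4'. The step needs attack at C3' and not at C4', which the ring size (six against seven) secures. It also needs the internal nucleophile to outrun fluoride, which is helped because any external nucleophile would have to approach the face shielded by the phenyl and bicyclic groups. The remaining C4'–O–SO3 group is no longer electrophilic, so a second displacement cannot follow.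

Step 12
Reactants: 19 hydrogen sulfate ester of the target
Product: 20 target lactone
Conditions: H2SO4 (cat.), H2O (3 equiv), THF, rt
Reagents that add atoms: none
Why: Acid-catalysed hydrolysis of the alkyl sulfate monoester with S–O cleavage, so C4' keeps its oxygen and its configuration; catalytic acid with a few equivalents of water should leave the lactone, the benzylic ether and the trisubstituted alkene untouched.

Compound list

1 | (R)-α-phellandrene, (5R)-2-methyl-5-(propan-2-yl)cyclohexa-1,3-diene | CC1=CC[C@H](C(C)C)C=C1 | starting material
2 | (R)-4-(tert-butyldimethylsilyloxy)cyclopent-2-en-1-one | O=C1C=C[C@H](O[Si](C)(C)C(C)(C)C)C1 | starting material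
3 | tricyclic silyloxy ketone, endo Diels–Alder adduct | CC1=C[C@@H]2[C@@H]3C(=O)C[C@@H](O[Si](C)(C)C(C)(C)C)[C@@H]3[C@H]1C[C@@H]2C(C)C | intermediate
4 | silyl dimethyl ketal of 3 | CC1=C[C@@H]2[C@@H]3C(OC)(OC)C[C@@H](O[Si](C)(C)C(C)(C)C)[C@@H]3[C@H]1C[C@@H]2C(C)C | intermediate (not isolated)
5 | hydroxy dimethyl ketal | CC1=C[C@@H]2[C@@H]3C(OC)(OC)C[C@@H](O)[C@@H]3[C@H]1C[C@@H]2C(C)C | intermediate
6 | (E)-cinnamyl alcohol | OC/C=C/c1ccccc1 | starting material
7 | tert-butyl (E)-cinnamyl carbonate | CC(C)(C)OC(=O)OC/C=C/c1ccccc1 | intermediate
8 | (S)-1-phenylallyl ether of 5 (ketal ether) | CC1=C[C@@H]2[C@@H]3C(OC)(OC)C[C@@H](O[C@@H](C=C)c4ccccc4)[C@@H]3[C@H]1C[C@@H]2C(C)C | intermediate (not isolated)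
9 | alkoxy ketone | CC1=C[C@@H]2[C@@H]3C(=O)C[C@@H](O[C@@H](C=C)c4ccccc4)[C@@H]3[C@H]1C[C@@H]2C(C)C | intermediate
10 | trimethylsilyl enol ether of 9 (double bond toward the former CH2) | CC1=C[C@@H]2[C@@H]3C(O[Si](C)(C)C)=C[C@@H](O[C@@H](C=C)c4ccccc4)[C@@H]3[C@H]1C[C@@H]2C(C)C | intermediate (not isolated)
11 | α-(trimethylsilyloxy) ketone (carbinol carbon undefined) | CC1=C[C@@H]2[C@@H]3C(=O)C(O[Si](C)(C)C)[C@@H](O[C@@H](C=C)c4ccccc4)[C@@H]3[C@H]1C[C@@H]2C(C)C | intermediate (not isolated)
12 | α-hydroxy ketone (carbinol carbon undefined) | CC1=C[C@@H]2[C@@H]3C(=O)C(O)[C@@H](O[C@@H](C=C)c4ccccc4)[C@@H]3[C@H]1C[C@@H]2C(C)C | intermediate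
13 | ester aldehyde, 2-(trimethylsilyl)ethyl endo-carboxylate with the α-alkoxy aldehyde side chain on C3 | CC1=C[C@@H]2[C@H](C(=O)OCC[Si](C)(C)C)[C@H]([C@@H](C=O)O[C@@H](C=C)c3ccccc3)[C@H]1C[C@@H]2C(C)C | intermediate
14 | diene ester (bis-allylic ether) | CC1=C[C@@H]2[C@H](C(=O)OCC[Si](C)(C)C)[C@H]([C@@H](C=C)O[C@@H](C=C)c3ccccc3)[C@H]1C[C@@H]2C(C)C | intermediate
15 | 2,5-cis-2,5-dihydrofuran ester | CC1=C[C@@H]2[C@H](C(=O)OCC[Si](C)(C)C)[C@H]([C@H]3C=C[C@@H](c4ccccc4)O3)[C@H]1C[C@@H]2C(C)C | intermediate
16 | diol ester (cis-diol anti to the C2' and C5' substituents) | CC1=C[C@@H]2[C@H](C(=O)OCC[Si](C)(C)C)[C@H]([C@@H]3O[C@H](c4ccccc4)[C@@H](O)[C@H]3O)[C@H]1C[C@@H]2C(C)C | intermediate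
17 | cyclic sulfate ester | CC1=C[C@@H]2[C@H](C(=O)OCC[Si](C)(C)C)[C@H]([C@@H]3O[C@H](c4ccccc4)[C@H]5OS(=O)(=O)O[C@@H]35)[C@H]1C[C@@H]2C(C)C | intermediate
18 | cyclic sulfate carboxylic acid (key-step precursor, formed as its carboxylate) | CC1=C[C@@H]2[C@H](C(=O)O)[C@H]([C@@H]3O[C@H](c4ccccc4)[C@H]5OS(=O)(=O)O[C@@H]35)[C@H]1C[C@@H]2C(C)C | intermediate (not isolated)
19 | hydrogen sulfate ester of the target at O4' (key-step product) | CC1=C[C@@H]2[C@@H]3C(=O)O[C@H]4[C@H](OS(=O)(=O)O)[C@@H](c5ccccc5)O[C@H]4[C@@H]3[C@H]1C[C@@H]2C(C)C | intermediate
20 | target lactone CNP0249919.1 | CC1=C[C@@H]2[C@@H]3C(=O)O[C@H]4[C@H](O)[C@@H](c5ccccc5)O[C@H]4[C@@H]3[C@H]1C[C@@H]2C(C)C | target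

Total: 12 steps. Longest linear sequence: 11 steps (steps 1, 2 and 4 to 12 from 1 and 2); step 3 is a one-step branch.

Least certain steps

Step 11 (key step). The desilylative ester cleavage and the opening of the sulfate run on similar time scales, so fluoride may open or eliminate the cyclic sulfate before the carboxylate is free, or the SN2 closure at the congested C3' may be slow enough for the sulfate to hydrolyse on work-up. Fallback: starting from 16, Bu4NF would cleave the ester to the diol acid F1. A Mitsunobu lactonisation (PPh3, DIAD, THF) would then activate a hydroxyl, and the carboxylate would displace it at C3' with inversion (six-membered against seven-membered closure), which gives 20 directly. The fallback returns to the route at 20.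

Step 1. The cyclopentenone is a weak dienophile, so at the temperature needed for cycloaddition the Lewis acid may instead isomerise or aromatise the diene, or strip silanol from the enone. Fallback: starting from 2, bromination and dehydrobromination (Br2, then Et3N, CH2Cl2) would give the 2-bromo enone F2, a much more reactive dienophile. Its cycloaddition with 1 under milder activation would give the α-bromo ketone F3, and Zn in AcOH would then remove the bromine. The zinc enolate can only protonate to the cis-fused ring, so the fallback returns at 3.

Step 9. The ring alkene is the more electron-rich of the two, and if its steric screening is not enough, osmylation there would compete and chemoselectivity would be poor. Fallback: starting from 15, Bu4NF would give the dihydrofuran acid F4, and iodolactonisation (I2, NaHCO3) would mask both the ring alkene and the acid as the iodolactone F5. Dihydroxylation (OsO4, NMO) then meets only the dihydrofuran alkene and gives the iodolactone diol F6, and sulfuryl diimidazole with NaH gives the iodolactone cyclic sulfate F7. Zn in AcOH/THF reopens the iodolactone to the alkene and the carboxyl group, which is 18 as the free acid; Et3N in MeCN then triggers the closure of step 11. The fallback returns at 18.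

Step 4. The hindered secondary copper alkoxide may convert slowly, and the neighbouring stereocentres may erode catalyst control at C5' (mismatched pairing or reversed sense), giving a mixture of ether epimers. Fallback: starting from 5, a rhodium-catalysed branched-selective hydroalkoxylation of phenylallene ([Rh(cod)Cl]2, a chiral bisphosphine, catalytic diphenyl phosphate, 1,2-dichloroethane) would form the same C5'–O bond without any metal alkoxide and give 8, which is hydrolysed to 9 as in step 4. The fallback returns at 8.

Further compounds

F1 | step 11 | diol acid (16 without the silylethyl group) | CC1=C[C@@H]2[C@H](C(=O)O)[C@H]([C@@H]3O[C@H](c4ccccc4)[C@@H](O)[C@H]3O)[C@H]1C[C@@H]2C(C)C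
F2 | step 1 | (R)-2-bromo-4-(tert-butyldimethylsilyloxy)cyclopent-2-en-1-one | O=C1C(Br)=C[C@H](O[Si](C)(C)C(C)(C)C)C1
F3 | step 1 | α-bromo ketone adduct (3 with bromine in place of the hydrogen on C2) | CC1=C[C@@H]2[C@]3(Br)C(=O)C[C@@H](O[Si](C)(C)C(C)(C)C)[C@@H]3[C@H]1C[C@@H]2C(C)C
F4 | step 9 | dihydrofuran acid (15 without the silylethyl group) | CC1=C[C@@H]2[C@H](C(=O)O)[C@H]([C@H]3C=C[C@@H](c4ccccc4)O3)[C@H]1C[C@@H]2C(C)C
F5 | step 9 | iodolactone (γ-lactone from the C2 carboxyl to C6, iodine on C5) | C[C@]1(I)[C@@H]2OC(=O)[C@H]3[C@@H]2[C@@H](C(C)C)C[C@@H]1[C@H]3[C@H]4C=C[C@@H](c5ccccc5)O4
F6 | step 9 | iodolactone diol | C[C@]1(I)[C@@H]2OC(=O)[C@H]3[C@@H]2[C@@H](C(C)C)C[C@@H]1[C@H]3[C@@H]4O[C@H](c5ccccc5)[C@@H](O)[C@H]4O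
F7 | step 9 | iodolactone cyclic sulfate | C[C@]1(I)[C@@H]2OC(=O)[C@H]3[C@@H]2[C@@H](C(C)C)C[C@@H]1[C@H]3[C@@H]4O[C@H](c5ccccc5)[C@H]6OS(=O)(=O)O[C@@H]46
F0 | step 4 | none | none
A1 | alternative 1 | endo-isopropenyl bicyclo[2.2.2]octenone spiro-ketal (product of the key step) | CC1=C[C@@H]2C(=O)[C@@]3(OCC(=O)O3)[C@H]1C[C@@H]2C(C)=C
A2 | alternative 1 | spiro-ketal 4-methylcyclohexa-2,4-dienone (masked o-benzoquinone) | CC1=C[C@]2(OCC(=O)O2)C(=O)C=C1
A3 | alternative 1 | isoprene | CC(=C)C=C
A4 | alternative 2 | tert-butyldimethylsilyl ether of the target (product of the key step) | CC1=C[C@@H]2[C@@H]3C(=O)O[C@H]4[C@H](O[Si](C)(C)C(C)(C)C)[C@@H](c5ccccc5)O[C@H]4[C@@H]3[C@H]1C[C@@H]2C(C)C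
A5 | alternative 2 | selenide ester (bicyclo[2.2.2]octa-2,5-diene-2-carboxylate of the 2-phenylselanyl oxolan-3-ol, selenide carbon undefined) | CC1=C[C@@H]2C(C(=O)O[C@H]3[C@H](O[Si](C)(C)C(C)(C)C)[C@@H](c4ccccc4)OC3[Se]c5ccccc5)=C[C@H]1C[C@@H]2C(C)C
A6 | alternative 3 | bis-silylated seco acid of the target (product of the key step) | CC1=C[C@@H]2[C@H](C(=O)O)[C@H]([C@@H]3O[C@H](c4ccccc4)[C@@H](O[Si](C)(C)C(C)(C)C)[C@@H]3O[Si](C)(C)C(C)(C)C)[C@H]1C[C@@H]2C(C)C
A7 | alternative 3 | cis-fused tertiary allylic δ-lactone | C[C@]12OC(=O)C[C@H]([C@@H]3O[C@H](c4ccccc4)[C@@H](O[Si](C)(C)C(C)(C)C)[C@@H]3O[Si](C)(C)C(C)(C)C)[C@H]1C[C@H](C(C)C)C=C2
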